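**Retrosynthetic overview**
1. Daucane numbering: C1 (quaternary, methyl) and C5 (CH) are the ring-fusion atoms; ring A = C1–C5 (C2 OAc, C4 OH/isopropyl); seven-membered ring = C5–C6(O-aroyl)–C7=C8(CH3)–C9(=O)–C10–C1; β = face of the C1 methyl.
2. Endgame: C6 ester ← 6α-alcohol 19 ← enedione 18 (hydroxyl-directed reduction); 18 ← two-carbon ring expansion of diquinane enone 14.
3. Key disconnection: C7–C8 and C5–C6 are made together by [2+2] photocycloaddition of ethoxyethyne across C5=C8 of 14; the strained cyclobutene then opens with cleavage of C5–C8, turning the cyclopentenone into the seven-membered enedione with the C7=C8 enone and the C6 oxygen in place.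
4. Enabling feature: the tetrasubstituted enone C5=C8–C9=O inside the five-membered ring C5/C8/C9/C10/C1, fused to ring A at C1–C5; it is the photoactive chromophore, and after cycloaddition its former double bond is the cyclobutene σ-bond flanked by the C9 acyl group and the C6 enol ether.
5. Ring order: ring A (bought as 2-methylcyclopentane-1,3-dione; C1/C2 by CBS desymmetrisation, C4 by manganese-mediated hydration) → cyclopentenone ring (alkyne hydration/aldol) → cyclobutene (light) → seven-membered ring (ring expansion).

Key step: step 10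

Remark: ethoxyethyne (hexane solution) and 4-acetoxybenzoyl chloride are taken as purchased; the C5 configuration of 18 is assumed to be the thermodynamic one (trans-fused), which is reasoned but not proven.

**Step 1**
Reactants: 1 2-methylcyclopentane-1,3-dione; 2 1-bromobut-2-yne
Product: 3 2-(but-2-yn-1-yl)-2-methylcyclopentane-1,3-dione
Conditions: NaOH (1 M aq, 1.05 equiv), 60 °C
Reagents that add atoms: 1-bromobut-2-yne (2), CC#CCBr
Why: C-alkylation of the stabilised 1,3-dione enolate with a propargylic bromide in water is the standard entry to 2,2-disubstituted cyclopentane-1,3-diones, and no stereocentre is formed.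

**Step 2**
Reactants: 3
Product: 4 (2R,3R)-2-(but-2-yn-1-yl)-3-hydroxy-2-methylcyclopentan-1-one
Conditions: (S)-2-methyl-CBS-oxazaborolidine (0.2 equiv), catecholborane (1.2 equiv), toluene, −78 °C; aq. NaOH work-up
Reagents that add atoms: none
Why: Corey–Bakshi–Shibata desymmetrisation, in which the (S)-catalyst should give the (R)-carbinol with the quaternary carbon as the large group and the carbonyl that can be attacked anti to the butynyl chain is the one reduced, so the hydroxyl ends cis to butynyl and trans to methyl (C1 and C2 of the target).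

**Step 3**
Reactants: 4
Product: 5 (2R,3R)-2-(but-2-yn-1-yl)-3-[(tert-butyldimethylsilyl)oxy]-2-methylcyclopentan-1-one
Conditions: TBSCl, imidazole, DMF, rt
Reagents that add atoms: tert-butyldimethylsilyl chloride, CC(C)(C)[Si](C)(C)Cl
Why: Silylation of the secondary alcohol blocks retro-aldol opening of the β-hydroxy ketone in the later basic steps.

**Step 4**
Reactants: 5; 6 acetone
Product: 7 (2R,3R)-2-(but-2-yn-1-yl)-3-[(tert-butyldimethylsilyl)oxy]-5-(2-hydroxypropan-2-yl)-2-methylcyclopentan-1-one (both C5 epimers)
Conditions: LDA, THF, −78 °C; acetone, −78 °C; aq. NH4Cl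
Reagents that add atoms: acetone (6), CC(C)=O
Why: Lithium enolate aldol addition, regiospecific because the ketone can enolise only toward the CH2 (the other α-carbon is quaternary); the new centre is removed in step 5.

**Step 5**
Reactants: 7
Product: 9 (2R,3R)-2-(but-2-yn-1-yl)-3-[(tert-butyldimethylsilyl)oxy]-2-methyl-5-(propan-2-ylidene)cyclopentan-1-one, via mesylate 8 (not isolated)
Conditions: MsCl, Et3N, CH2Cl2, 0 °C; then DBU, rt
Reagents that add atoms: none
Why: Mesylation of the tertiary aldol and E1cB elimination give the conjugated isopropylidene ketone; an endocyclic enone isomer would converge in step 6.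

**Step 6**
Reactants: 9
Product: 10 (2R,3R,5S)-2-(but-2-yn-1-yl)-3-[(tert-butyldimethylsilyl)oxy]-5-hydroxy-2-methyl-5-(propan-2-yl)cyclopentan-1-one
Conditions: Mn(dpm)3 (dpm = 2,2,6,6-tetramethylheptane-3,5-dionate, 10 mol %), PhSiH3, O2 (1 atm), i-PrOH/CH2Cl2, 0 °C
Reagents that add atoms: dioxygen, O=O
Why: Mukaiyama-type reductive α-hydroxylation of an enone: manganese hydride transfers H to the β-carbon, the tertiary α-keto radical at C4 is trapped by O2 and the peroxide is reduced by the silane, with oxygen entering anti to the butynyl and silyloxy groups (both on the α face) to set the 4β-hydroxyl.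

**Step 7**
Reactants: 10
Product: 12 (4S,6R,6aS)-6-[(tert-butyldimethylsilyl)oxy]-4-hydroxy-3,6a-dimethyl-4-(propan-2-yl)-4,5,6,6a-tetrahydropentalen-2(1H)-one, via 1,4-diketone 11 (not isolated)
Conditions: Ph3PAuNTf2 (5 mol %), H2O (5 equiv), 1,4-dioxane, 60 °C; then KOH, MeOH, 60 °C
Reagents that add atoms: water, O
Why: Gold-catalysed alkyne hydration, made regioselective by 5-exo attack of the C5 carbonyl oxygen on the proximal alkyne carbon, gives the 1,4-diketone, whose only productive enolate (C8) closes on C5 in an intramolecular aldol condensation to the cyclopentenone without touching a stereocentre.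

**Step 8**
Reactants: 12
Product: 13 (4S,6R,6aS)-4,6-dihydroxy-3,6a-dimethyl-4-(propan-2-yl)-4,5,6,6a-tetrahydropentalen-2(1H)-one
Conditions: HF·pyridine, THF, 0 °C to rt
Reagents that add atoms: none
Why: Fluoride cleavage of the secondary silyl ether; the enone and the tertiary alcohol (whose ionisation would place a cation next to the electron-poor enone carbon) should survive.

**Step 9**
Reactants: 13
Product: 14 (1R,3S,6aS)-3-hydroxy-4,6a-dimethyl-5-oxo-3-(propan-2-yl)-1,2,3,5,6,6a-hexahydropentalen-1-yl acetate
Conditions: Ac2O, pyridine, DMAP (cat.), CH2Cl2, 0 °C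
Reagents that add atoms: acetic anhydride, CC(=O)OC(C)=O
Why: DMAP-catalysed acetylation is selective for the secondary C2 hydroxyl over the hindered tertiary C4 hydroxyl, which is kept free for steps 10 and 12.

**Step 10**
Reactants: 14; 15 ethoxyethyne
Product: 16 cyclobutene photoadduct of 14: C6(OEt)=C7H bridges C5 and C8, new bonds C5–C6 and C8–C7 both on the β face, cyclobutene cis-fused to the cyclopentanone of a cis-diquinane
Conditions: hν (365 nm), 15 (10 equiv), CH2Cl2/hexane, −60 °C
Reagents that add atoms: ethoxyethyne (15), C#COCC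
Why: Proposed new method: excitation of the cyclopentenone chromophore and intersystem crossing give the triplet enone, which adds the ynol ether stepwise through a 1,4-biradical and closes to the cyclobutene, forming C7–C8 and C5–C6 in one operation; the closest known reactions are the [2+2] photocycloaddition of cyclopentenones with simple alkynes to bicyclo[3.2.0]hept-6-en-2-ones and the head-to-tail photocycloaddition of enones with ketene acetals and enol ethers, the 1-alkoxyalkyne partner being the untested element. The four-membered ring closes by intermolecular [2+2] addition across C5=C8 and has to be cis-fused to the five-membered ring C5/C8/C9/C10/C1. The two new stereocentres C5 and C8 are fixed by ring strain alone (only addition on the face of the C1 methyl keeps ring A and the cyclopentanone cis-fused), and both are erased again when the cyclobutene opens in step 11, so no facial selectivity beyond this has to be secured. The selectivity the step needs is head-to-tail regiochemistry (oxygen-bearing carbon to the β-carbon C5), which the polarisation of the electron-rich ynol ether should provide as it does for ketene acetals, reinforced by a hydrogen bond from the β-oriented C4 hydroxyl to the ether oxygen. Irradiation at 365 nm and low temperature keeps the β,γ-unsaturated ketone product from absorbing, which suppresses the 1,3-acyl shift known for such adducts.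

**Step 11**
Reactants: 16
Product: 18 (1R,3S,3aS,8aS)-3-hydroxy-6,8a-dimethyl-4,7-dioxo-3-(propan-2-yl)-1,2,3,3a,4,7,8,8a-octahydroazulen-1-yl acetate, via ethoxydienone 17 (not isolated)
Conditions: BF3·OEt2 (0.2 equiv), 2,6-di-tert-butylpyridine (0.3 equiv), CH2Cl2, −78 to −20 °C; then 0.1 M HCl, THF, 0 °C to rt
Reagents that add atoms: water, O
Why: Acid-promoted two-carbon ring expansion of an enone–alkyne photoadduct (bicyclo[3.2.0]hept-6-en-2-one to cyclohepta-2,4-dienone): boron trifluoride on the C9 carbonyl heterolyses the strained C5–C8 bond as an enolate/2-ethoxyallyl cation pair that collapses to dienone 17 with the C7=C8 enone in place, and dilute acid then hydrolyses the enol ether and protonates C5, which, being epimerisable next to the C6 carbonyl, should settle as the trans-fused isomer (C6 cis to the hydrogen-bonding C4 hydroxyl and trans to isopropyl).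

**Step 12**
Reactants: 18
Product: 19 (1R,3S,3aR,4R,8aS)-3,4-dihydroxy-6,8a-dimethyl-7-oxo-3-(propan-2-yl)-1,2,3,3a,4,7,8,8a-octahydroazulen-1-yl acetate
Conditions: Me4NBH(OAc)3 (5 equiv), MeCN/AcOH (1:1), −30 °C
Reagents that add atoms: none
Why: Evans–Saksena hydroxyl-directed reduction: the acetoxyborohydride exchanges onto the C4 hydroxyl and delivers hydride internally to the face of the C6 carbonyl turned toward ring A, giving the 6α-alcohol (H6 anti to H5), while the C9 carbonyl, which has no hydroxyl within reach, and the double bond are left alone.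

**Step 13**
Reactants: 19; 20 4-acetoxybenzoyl chloride
Product: 21 (1R,3S,3aR,4R,8aS)-1-(acetyloxy)-3-hydroxy-6,8a-dimethyl-7-oxo-3-(propan-2-yl)-1,2,3,3a,4,7,8,8a-octahydroazulen-4-yl 4-(acetyloxy)benzoate
Conditions: 20 (1.5 equiv), pyridine, DMAP (cat.), CH2Cl2, 0 °C to rt
Reagents that add atoms: 4-acetoxybenzoyl chloride (20), CC(=O)Oc1ccc(cc1)C(Cl)=O
Why: DMAP-catalysed acylation of the only secondary hydroxyl (C6); the tertiary C4 hydroxyl does not react.

**Step 14**
Reactants: 21
Product: 22 target, (1R,3S,3aR,4R,8aS)-1-(acetyloxy)-3-hydroxy-6,8a-dimethyl-7-oxo-3-(propan-2-yl)-1,2,3,3a,4,7,8,8a-octahydroazulen-4-yl 4-hydroxybenzoate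
Conditions: NH4OAc (8 equiv), MeOH/H2O (4:1), rt
Reagents that add atoms: none
Why: Aryl acetates are cleaved under these near-neutral conditions far faster than the alkyl acetate at C2 or the benzoate at C6, so only the phenol is released.

**Compound list**
1 | 2-methylcyclopentane-1,3-dione | CC1C(=O)CCC1=O | starting material
2 | 1-bromobut-2-yne | CC#CCBr | starting material
3 | 2-(but-2-yn-1-yl)-2-methylcyclopentane-1,3-dione | CC#CCC1(C)C(=O)CCC1=O | intermediate
4 | (2R,3R)-2-(but-2-yn-1-yl)-3-hydroxy-2-methylcyclopentan-1-one (OH cis to butynyl) | O=C1CC[C@@H](O)[C@@]1(C)CC#CC | intermediate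
5 | TBS ether of 4 | O=C1CC[C@@H](O[Si](C)(C)C(C)(C)C)[C@@]1(C)CC#CC | intermediate
6 | acetone | CC(C)=O | starting material
7 | aldol adduct of 5 with acetone (mixture at the new ring carbon) | O=C1C(C(C)(C)O)C[C@@H](O[Si](C)(C)C(C)(C)C)[C@@]1(C)CC#CC | intermediate
8 | tertiary mesylate of 7 | O=C1C(C(C)(C)OS(C)(=O)=O)C[C@@H](O[Si](C)(C)C(C)(C)C)[C@@]1(C)CC#CC | intermediate (not isolated)
9 | isopropylidene ketone | O=C1C(=C(C)C)C[C@@H](O[Si](C)(C)C(C)(C)C)[C@@]1(C)CC#CC | intermediate
10 | (2R,3R,5S)-α-hydroxy ketone (4β-OH, 4α-isopropyl in daucane terms) | O=C1[C@@](O)(C(C)C)C[C@@H](O[Si](C)(C)C(C)(C)C)[C@@]1(C)CC#CC | intermediate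
11 | (2R,3R,5S)-3-silyloxy-5-hydroxy-2-methyl-2-(2-oxobutyl)-5-isopropylcyclopentan-1-one | O=C1[C@@](O)(C(C)C)C[C@@H](O[Si](C)(C)C(C)(C)C)[C@@]1(C)CC(=O)CC | intermediate (not isolated)
12 | diquinane enone, C2 OTBS (α), C4 OH (β), C1 methyl (β) | O=C1C[C@]2(C)[C@H](O[Si](C)(C)C(C)(C)C)C[C@](O)(C(C)C)C2=C1C | intermediate
13 | diquinane enone diol | O=C1C[C@]2(C)[C@H](O)C[C@](O)(C(C)C)C2=C1C | intermediate
14 | diquinane enone, C2 acetate, free C4 hydroxyl | O=C1C[C@]2(C)[C@H](OC(C)=O)C[C@](O)(C(C)C)C2=C1C | intermediate
15 | ethoxyethyne | C#COCC | starting material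
16 | ethoxycyclobutene photoadduct (C5–C6 and C8–C7 on the β face) | O=C1C[C@]2(C)[C@H](OC(C)=O)C[C@](O)(C(C)C)[C@@]23C(OCC)=C[C@@]13C | intermediate
17 | 6-ethoxy-5,7-dienone (ring-expanded enol ether; C1, C2, C4 as in 14) | CC(=O)O[C@@H]1C[C@](O)(C(C)C)C2=C(OCC)C=C(C)C(=O)C[C@]12C | intermediate (not isolated)
18 | enedione, trans-fused (H5 α) | CC(=O)O[C@@H]1C[C@](O)(C(C)C)[C@H]2C(=O)C=C(C)C(=O)C[C@]12C | intermediate
19 | 6α-alcohol | CC(=O)O[C@@H]1C[C@](O)(C(C)C)[C@H]2[C@H](O)C=C(C)C(=O)C[C@]12C | intermediate
20 | 4-acetoxybenzoyl chloride | CC(=O)Oc1ccc(cc1)C(Cl)=O | starting material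
21 | C6 4-acetoxybenzoate | CC(=O)O[C@@H]1C[C@](O)(C(C)C)[C@H]2[C@H](OC(=O)c3ccc(OC(C)=O)cc3)C=C(C)C(=O)C[C@]12C | intermediate
22 | target | CC(=O)O[C@@H]1C[C@](O)(C(C)C)[C@H]2[C@H](OC(=O)c3ccc(O)cc3)C=C(C)C(=O)C[C@]12C | target

Total step count: 14. Longest linear sequence: 14 steps (1 → 22).

**Steps most likely to fail**

1. Step 10 (Proposed new method). The cycloaddition may go head-to-head, the biradical may revert because closure at the doubly neopentyl C5 is slow, or the adduct may undergo a secondary 1,3-acyl shift. Fallback with known chemistry, from 14 back to 18: irradiation of 14 with 1,1-diethoxyethene, whose head-to-tail addition to enones is well established, should give the cyclobutanone diethyl ketal F1; TMSOTf/i-Pr2NEt (ketal-to-enol-ether elimination) should then give the O-silylated ethoxycyclobutene F2, the C4 hydroxyl being silylated in the same pot; F2 is taken through the conditions of step 11, where the aqueous acid also removes the silyl ether, and the route is rejoined at 18.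

2. Step 11. The tertiary C4 hydroxyl may ionise and be lost once it is allylic to the enol ether, the cyclobutene enol ether may be hydrolysed to a cyclobutanone before the ring opens, or C5 may not equilibrate fully to the trans-fused isomer. Fallback, from 16 back to 18: 16 is hydrolysed on purpose with dilute aqueous acid to the cyclobutanone F3 (C5 is still sp3 there, so nothing can ionise); TMSOTf/Et3N silylates the C4 hydroxyl and the more acidic cyclobutanone, which can enolise only toward C7, to give the siloxycyclobutene F4; ring opening with the same catalytic Lewis acid or on warming gives the silyl dienol ether F5; buffered fluoride (TBAF/AcOH) then releases 18 without acid meeting the allylic carbinol.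

3. Step 12. Hydride may arrive from the open face (6β-alcohol) if exchange of the borohydride onto the hindered tertiary hydroxyl is slow, or the enedione may be reduced in the conjugate sense. Fallback, from 18 to 21: external hydride (NaBH4, CeCl3, MeOH, −78 °C) should attack the C6 carbonyl, activated by the neighbouring hydroxyl, from the exposed face to give the 6β-alcohol F6; Mitsunobu esterification of F6 with 4-acetoxybenzoic acid (PPh3, DIAD) then installs the ester with inversion and gives 21 directly.

**Further compounds**
F1 | step 10 | cyclobutanone diethyl ketal photoadduct (ketal carbon on C5) | O=C1C[C@]2(C)[C@H](OC(C)=O)C[C@](O)(C(C)C)[C@@]23C(OCC)(OCC)C[C@@]13C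
F2 | step 10 | O-trimethylsilyl ether of ethoxycyclobutene 16 | O=C1C[C@]2(C)[C@H](OC(C)=O)C[C@](O[Si](C)(C)C)(C(C)C)[C@@]23C(OCC)=C[C@@]13C
F3 | step 11 | cyclobutanone from hydrolysis of 16 | O=C1C[C@]2(C)[C@H](OC(C)=O)C[C@](O)(C(C)C)[C@@]23C(=O)C[C@@]13C
F4 | step 11 | bis-trimethylsilyl siloxycyclobutene | O=C1C[C@]2(C)[C@H](OC(C)=O)C[C@](O[Si](C)(C)C)(C(C)C)[C@@]23C(O[Si](C)(C)C)=C[C@@]13C
F5 | step 11 | ring-expanded silyl dienol ether | CC(=O)O[C@@H]1C[C@](O[Si](C)(C)C)(C(C)C)C2=C(O[Si](C)(C)C)C=C(C)C(=O)C[C@]12C
F6 | step 12 | 6β-alcohol (C6 epimer of 19) | CC(=O)O[C@@H]1C[C@](O)(C(C)C)[C@H]2[C@@H](O)C=C(C)C(=O)C[C@]12C
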